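Readings and results stem from a simulated flask from invented constants; noise was put on by code.

No rate constant was known to me, so I read the order in free catalyst directly from the runs.

| setting | blue | grey | violet | flask |
|---|---|---|---|---|
| starting material | 38 mM | 38 mM | 19 mM | 38 mM |
| second substrate | 19 mM | 19 mM | 19 mM | 19.0 mM |
| reagent | 30.4 mM | 30.4 mM | 30.4 mM | 30.4 mM |
| free catalyst | 2.1 mM | 3.2 mM | 4.2 mM | 4.2 mM |
| remark | run made earlier | run made earlier | run made earlier |  |

- blue (time / d: target / %, starting material / %): 1.25: 43, 57; 2.50: 56, 46; 4.00: 59, 40; 5.00: 62, 36; 6.00: 65, 40
- grey (time / d: target / %, starting material / %): 0.500: 36, 65; 1.04: 53, 49; 1.67: 57, 41; 3.00: 62, 37; 6.00: 69, 32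
- violet (time / d: target / %, starting material / %): 0.500: 49, 53; 1.04: 65, 40; 1.67: 76, 25; 3.00: 85, 14; 6.00: 92, 4

(each reading ± 2 percentage points)

- the analysis behind the earlier runs scatters by 2 percentage points, standard deviation
- what is bound to the catalyst counts as converted
- no earlier run changes the charge of second substrate; that part of a forecast is a guess

- apparent order in second substrate when 30% of the starting material are converted (percent change of the rate of making target for one percent more second substrate charged)
- apparent order in free catalyst when 30% of the starting material are converted (percent change of the rate of making target for one percent more free catalyst charged)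

The blue and grey runs have equal charges except free catalyst, 2.1 mM against 3.2 mM. Blue showed 43% target after 1.25 d; grey, interpolated between its first two readings, reached that at 0.722 d. If the rate goes as a power of the catalyst charged, the time to equal conversion goes inversely as that power, so I took the catalyst exponent, the logarithm of the time ratio over the logarithm of the charge ratio: 1.30. It is a reading and carries the scatter of 2 percentage points. Applied to blue's 56% at 2.50 d, it puts grey there at 1.45 d, and grey did lie between 53% at 1.04 d and 57% at 1.67 d.

The flask is the grey run with 4.2 mM free catalyst, so I expected grey's curve on a shorter clock: its 53% at 0.730 d. I expected the same end as well. Grey showed 26.2 mM target, more than the second substrate charged, 19 mM, so I took second substrate to be no partner in making target but a holder of catalyst, and committed to a negative order in [second substrate], a guess. The limiting reagent I took to be the reagent, which caps both at 80.0%, and grey was creeping at 69%. The violet run, with half the starting material and reagent above it, reached 92%.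

The forecast, unlike my reckoning, gave 2.2 and 0.85, holding that “the second substrate runs out”. The flask gave −0.82 in second substrate and 1.4 in free catalyst, against my 1.30; it held 51.5% target after 0.800 d, and 67.7% after 8.00 d with reagent at 0%.

    starting material + free catalyst ⇌ catalyst intermediate A (K = 850 /M, k = 0.00790 /M/s)
    reagent + catalyst intermediate A → free catalyst + target (k = 0.0310 /M/s)
    second substrate + free catalyst ⇌ catalyst intermediate B (K = 600 /M, k = 0.00490 /M/s)
    reagent + catalyst intermediate B → free catalyst + second product (k = 0.00270 /M/s)
    2 catalyst intermediate B ⇌ resting dimer (K = 5200 /M, k = 0.00900 /M/s)

In the flask at 0.322 d, starting material took up free catalyst 2.7 times as fast as second substrate did, each forward step counted by itself. Yet after 0.800 d the flask had 17.1% of its catalyst free, and the resting dimer, its resting state, held more than any other form, at 45.7%.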